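**Retrosynthetic overview**
1. Target 10 ⇒ formyl acid 9 (C3 CH2OH from CHO by a final hydride reduction) ⇒ benzyl ester 8 (free CO2H by hydrogenolysis).
2. 8 ⇒ aryl iodide 5 + CO + phenol 7: the depside carbonyl is stitched in from carbon monoxide in one new three-component Pd step that forms both the Ar–C(=O) and the C(=O)–OAr bond.
3. 5 ⇒ 4 ⇒ 1: iodination of the mirror-symmetric aldehyde 4 (its two free ring positions are equivalent), which comes from lithiation/formylation of 3,5-dimethoxytoluene between the two OMe groups.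
4. 7 ⇒ 6: benzyl ester of 3-methylorsellinic acid.
5. No ring is formed; both benzene rings are bought intact.

Assumption: the target SMILES contains no stereocentre or stereogenic double bond, so the compound is achiral and no stereocontrol is needed; 2,4-dihydroxy-3,6-dimethylbenzoic acid (6) is taken as a catalogue compound.

**Step 1**
Reactants: 1 3,5-dimethoxytoluene
Product: 4 2,6-dimethoxy-4-methylbenzaldehyde, via aryllithium 2 (not isolated), via lithium hemiaminolate 3 (not isolated)
Conditions: n-BuLi, TMEDA, Et2O, 0 °C to rt; DMF, 0 °C to rt; 1 M HCl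
Reagents that add atoms: n-butyllithium [Li]CCCC (lithium, present in 2 and 3 only); N,N-dimethylformamide CN(C)C=O
Why: Directed ortho-metalation places lithium on the carbon between the two cooperating OMe groups, and the aryllithium adds to DMF to give a stable hemiaminolate that releases the aldehyde on acidic work-up (Bouveault formylation); the only stereocentre is the transient racemic one in 3.

**Step 2**
Reactants: 4 2,6-dimethoxy-4-methylbenzaldehyde
Product: 5 3-iodo-2,6-dimethoxy-4-methylbenzaldehyde
Conditions: NIS (1.0 equiv), TFA (cat.), MeCN, rt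
Reagents that add atoms: N-iodosuccinimide O=C1CCC(=O)N1I
Why: Electrophilic aromatic iodination; the two free positions of 4 are equivalent by symmetry and each is ortho to one OMe and para to the other, so only one mono-iodide can form, and one equivalent of NIS on the CHO-deactivated ring limits di-iodination.

**Step 3**
Reactants: 6 2,4-dihydroxy-3,6-dimethylbenzoic acid
Product: 7 benzyl 2,4-dihydroxy-3,6-dimethylbenzoate
Conditions: BnBr, KHCO3, DMF, rt
Reagents that add atoms: benzyl bromide BrCc1ccccc1
Why: Carboxylate O-alkylation (SN2); bicarbonate deprotonates only the carboxylic acid and not the phenols, so the benzyl ester forms selectively.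

**Step 4**
Reactants: 5 3-iodo-2,6-dimethoxy-4-methylbenzaldehyde; 7 benzyl 2,4-dihydroxy-3,6-dimethylbenzoate
Product: 8 benzyl 4-[(3-formyl-2,4-dimethoxy-6-methylbenzoyl)oxy]-2-hydroxy-3,6-dimethylbenzoate
Conditions: Pd(OAc)2 (5 mol %), Xantphos (6 mol %), CO (1 atm), K3PO4, toluene, 80 °C
Reagents that add atoms: carbon monoxide [C-]#[O+]
Why: Proposed new method: a three-component carbonylative depside coupling in which Pd(0)/Xantphos inserts into the C–I bond of 5, CO insertion is driven by relief of di-ortho strain in the aryl–Pd species, the more acidic non-chelated 4-O phenoxide of 7 (the 2-OH is locked in a hydrogen bond to the ester C=O) replaces iodide on Pd, and the wide bite angle promotes C(acyl)–O reductive elimination to the hindered aryl ester, while the aldehyde and benzyl ester are expected to be inert to Pd(0)/CO at 80 °C; the closest known reaction type is Pd-catalysed aryloxycarbonylation of unhindered aryl halides with simple phenols, which has not been shown for a 2,6-disubstituted electron-rich aryl iodide with an ortho-substituted polyfunctional phenol or used to make a depside; no stereocentre is formed.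

**Step 5**
Reactants: 8 benzyl 4-[(3-formyl-2,4-dimethoxy-6-methylbenzoyl)oxy]-2-hydroxy-3,6-dimethylbenzoate
Product: 9 4-[(3-formyl-2,4-dimethoxy-6-methylbenzoyl)oxy]-2-hydroxy-3,6-dimethylbenzoic acid
Conditions: H2 (1 atm), 10% Pd/C, EtOAc, rt, stopped at full conversion
Reagents that add atoms: none
Why: Catalytic hydrogenolysis of a benzyl ester is fast in EtOAc, whereas the di-ortho-methoxy aryl aldehyde and the aryl ester react far more slowly; any aldehyde that is reduced to the alcohol is already target 10 and converges in step 6.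

**Step 6**
Reactants: 9 4-[(3-formyl-2,4-dimethoxy-6-methylbenzoyl)oxy]-2-hydroxy-3,6-dimethylbenzoic acid
Product: 10 2-hydroxy-4-{[3-(hydroxymethyl)-2,4-dimethoxy-6-methylbenzoyl]oxy}-3,6-dimethylbenzoic acid
Conditions: NaBH4 (2 equiv), THF/MeOH, 0 °C; then cold aqueous work-up at pH 3
Reagents that add atoms: none
Why: Chemoselective NaBH4 reduction of the aryl aldehyde (hydride addition); the carboxylate and the 2,6-disubstituted, hindered depside ester are inert at 0 °C, and the new CH2OH carbon is not a stereocentre.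

**Compound list**
1 | 3,5-dimethoxytoluene (1,3-dimethoxy-5-methylbenzene) | COc1cc(C)cc(OC)c1 | starting material
2 | (2,6-dimethoxy-4-methylphenyl)lithium | [Li]c1c(OC)cc(C)cc1OC | intermediate (not isolated)
3 | lithium (dimethylamino)(2,6-dimethoxy-4-methylphenyl)methanolate (racemic, transient) | [Li+].[O-]C(N(C)C)c1c(OC)cc(C)cc1OC | intermediate (not isolated)
4 | 2,6-dimethoxy-4-methylbenzaldehyde | COc1cc(C)cc(OC)c1C=O | intermediate
5 | 3-iodo-2,6-dimethoxy-4-methylbenzaldehyde | COc1cc(C)c(I)c(OC)c1C=O | intermediate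
6 | 2,4-dihydroxy-3,6-dimethylbenzoic acid (3-methylorsellinic acid) | Cc1cc(O)c(C)c(O)c1C(=O)O | starting material
7 | benzyl 2,4-dihydroxy-3,6-dimethylbenzoate | Cc1cc(O)c(C)c(O)c1C(=O)OCc1ccccc1 | intermediate
8 | benzyl 4-[(3-formyl-2,4-dimethoxy-6-methylbenzoyl)oxy]-2-hydroxy-3,6-dimethylbenzoate | COc1cc(C)c(C(=O)Oc2cc(C)c(C(=O)OCc3ccccc3)c(O)c2C)c(OC)c1C=O | intermediate
9 | 4-[(3-formyl-2,4-dimethoxy-6-methylbenzoyl)oxy]-2-hydroxy-3,6-dimethylbenzoic acid | COc1cc(C)c(C(=O)Oc2cc(C)c(C(=O)O)c(O)c2C)c(OC)c1C=O | intermediate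
10 | 2-hydroxy-4-{[3-(hydroxymethyl)-2,4-dimethoxy-6-methylbenzoyl]oxy}-3,6-dimethylbenzoic acid (achiral) | COc1cc(C)c(C(=O)Oc2cc(C)c(C(=O)O)c(O)c2C)c(OC)c1CO | target

**Totals**
Total step count: 6. Longest linear sequence: 5 steps (steps 1, 2, 4, 5, 6).

**Three steps most likely to fail**

Step 4 (the proposed new carbonylative depside coupling). It may fail through slow acyl–O bond formation with the hindered phenoxide, hydrodeiodination, or Pd attack on the benzyl ester. The fallback uses known chemistry only, sets out from 5 and comes back to the route at 8. The aldehyde of 5 is masked with trimethyl orthoformate (MeOH, cat. PPTS) as 2-(dimethoxymethyl)-4-iodo-1,3-dimethoxy-5-methylbenzene F1. Iodine–lithium exchange (n-BuLi, THF, −78 °C) gives [3-(dimethoxymethyl)-2,4-dimethoxy-6-methylphenyl]lithium F2, which is carboxylated with CO2 to lithium 3-(dimethoxymethyl)-2,4-dimethoxy-6-methylbenzoate F3. Work-up with 2 M HCl frees both the acid and the aldehyde, giving 3-formyl-2,4-dimethoxy-6-methylbenzoic acid F4. Classical depside esterification with trifluoroacetic anhydride in toluene at rt then activates F4 as 3-formyl-2,4-dimethoxy-6-methylbenzoic trifluoroacetic anhydride F5, which acylates the free 4-OH of 7 to give 8.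

Step 5 (hydrogenolysis in the presence of the aryl aldehyde). The risk is over-reduction of CHO through CH2OH to CH3. The fallback avoids hydrogenation altogether, sets out from 6 (and uses 5) and comes back at 9. Acid 6 is esterified with 4-methoxybenzyl chloride (KHCO3, DMF) to 4-methoxybenzyl 2,4-dihydroxy-3,6-dimethylbenzoate F6. Coupling of F6 with 5 and CO under the step 4 conditions gives 4-methoxybenzyl 4-[(3-formyl-2,4-dimethoxy-6-methylbenzoyl)oxy]-2-hydroxy-3,6-dimethylbenzoate F7. TFA with anisole as cation scavenger in CH2Cl2 at 0 °C cleaves the PMB ester to give 9; the aldehyde, the depside ester and the methyl ethers tolerate these conditions.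

Step 2 (mono-iodination of the aldehyde-bearing ring). The risks are low conversion, di-iodination or ipso-deformylation. The fallback halogenates an aldehyde-free, more electron-rich ring and carries the hydroxymethyl group protected; it sets out from 4 and comes back at 10. Aldehyde 4 is reduced (NaBH4, MeOH) to (2,6-dimethoxy-4-methylphenyl)methanol F8 and silylated (TBSCl, imidazole, DMF) to tert-butyl[(2,6-dimethoxy-4-methylphenyl)methoxy]dimethylsilane F9. Iodination (NIS, MeCN, 0 °C, no acid) gives tert-butyl[(3-iodo-2,6-dimethoxy-4-methylphenyl)methoxy]dimethylsilane F10, again a single regioisomer by symmetry. Carbonylative coupling with 7 as in step 4 gives benzyl 4-{[3-({[tert-butyl(dimethyl)silyl]oxy}methyl)-2,4-dimethoxy-6-methylbenzoyl]oxy}-2-hydroxy-3,6-dimethylbenzoate F11. Hydrogenolysis (H2, Pd/C, EtOAc) gives 4-{[3-({[tert-butyl(dimethyl)silyl]oxy}methyl)-2,4-dimethoxy-6-methylbenzoyl]oxy}-2-hydroxy-3,6-dimethylbenzoic acid F12, and HF·pyridine in THF at 0 °C removes the silyl group to give 10.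

**Further compounds**
F1 | step 4 | 2-(dimethoxymethyl)-4-iodo-1,3-dimethoxy-5-methylbenzene | COc1cc(C)c(I)c(OC)c1C(OC)OC
F2 | step 4 | [3-(dimethoxymethyl)-2,4-dimethoxy-6-methylphenyl]lithium | [Li]c1c(C)cc(OC)c(C(OC)OC)c1OC
F3 | step 4 | lithium 3-(dimethoxymethyl)-2,4-dimethoxy-6-methylbenzoate | [Li+].[O-]C(=O)c1c(C)cc(OC)c(C(OC)OC)c1OC
F4 | step 4 | 3-formyl-2,4-dimethoxy-6-methylbenzoic acid | COc1cc(C)c(C(=O)O)c(OC)c1C=O
F5 | step 4 | 3-formyl-2,4-dimethoxy-6-methylbenzoic trifluoroacetic anhydride | COc1cc(C)c(C(=O)OC(=O)C(F)(F)F)c(OC)c1C=O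
F6 | step 5 | 4-methoxybenzyl 2,4-dihydroxy-3,6-dimethylbenzoate | Cc1cc(O)c(C)c(O)c1C(=O)OCc1ccc(OC)cc1
F7 | step 5 | 4-methoxybenzyl 4-[(3-formyl-2,4-dimethoxy-6-methylbenzoyl)oxy]-2-hydroxy-3,6-dimethylbenzoate | COc1cc(C)c(C(=O)Oc2cc(C)c(C(=O)OCc3ccc(OC)cc3)c(O)c2C)c(OC)c1C=O
F8 | step 2 | (2,6-dimethoxy-4-methylphenyl)methanol | COc1cc(C)cc(OC)c1CO
F9 | step 2 | tert-butyl[(2,6-dimethoxy-4-methylphenyl)methoxy]dimethylsilane | COc1cc(C)cc(OC)c1CO[Si](C)(C)C(C)(C)C
F10 | step 2 | tert-butyl[(3-iodo-2,6-dimethoxy-4-methylphenyl)methoxy]dimethylsilane | COc1cc(C)c(I)c(OC)c1CO[Si](C)(C)C(C)(C)C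
F11 | step 2 | benzyl 4-{[3-({[tert-butyl(dimethyl)silyl]oxy}methyl)-2,4-dimethoxy-6-methylbenzoyl]oxy}-2-hydroxy-3,6-dimethylbenzoate | COc1cc(C)c(C(=O)Oc2cc(C)c(C(=O)OCc3ccccc3)c(O)c2C)c(OC)c1CO[Si](C)(C)C(C)(C)C
F12 | step 2 | 4-{[3-({[tert-butyl(dimethyl)silyl]oxy}methyl)-2,4-dimethoxy-6-methylbenzoyl]oxy}-2-hydroxy-3,6-dimethylbenzoic acid | COc1cc(C)c(C(=O)Oc2cc(C)c(C(=O)O)c(O)c2C)c(OC)c1CO[Si](C)(C)C(C)(C)C
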